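**Retrosynthetic overview**
1. Feature: ring B (C1'–C6') is pentasubstituted. C3'–OH and C5'–OMe sit meta to each other across C4'–H, and C2' and C6' each carry a prenyl group and flank C1', which is bonded to C2 of the benzofuran. At the dihydro level this pattern is the mono methyl enol ether of a mirror-symmetric 4,6-diprenyl-5-arylcyclohexane-1,3-dione, whose prenyl-bearing carbons are ordinary carbonyl α-carbons.
2. Key disconnection: the dione ring is cut at C1'–C2' (Michael) and C3'–C4' (Claisen). This gives an α-prenyl (benzofuran-2-yl)methylidene methyl ketone and methyl 5-methylhex-4-enoate.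
3. Precursors: the enone comes from a Horner–Wadsworth–Emmons reaction of a 6-silyloxybenzofuran-2-carbaldehyde with a C-prenylated β-ketophosphonate. The ester comes from a Johnson–Claisen rearrangement.
4. End game: O-methylation of the symmetric dione tells the two oxygens apart. The vinylogous ester is raised to a silyl dienol ether so that DDQ can dehydrogenate it cold and the phenol emerges masked, which blocks oxidative chromene closure. The 6-OH travels as a triisopropylsilyl ether rather than a second methyl ether, so one fluoride step frees both phenols and the C5'-OMe is never at risk.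
5. Ring order: the benzofuran (rings A and C) is bought, ring B is closed as a saturated dione in step 6 and becomes aromatic in step 9.

Key step: step 6

Remark: the target has no stereocentre and no stereogenic double bond. The three ring stereocentres made in step 6 are transient, so chiral intermediates are racemic and diastereomers of 16–19 may be carried on together.

**Step 1**
Reactants: 1 benzofuran-6-ol
Product: 2 6-(triisopropylsilyloxy)benzofuran
Conditions: TIPSCl, imidazole, DMF, rt
Reagents that add atoms: triisopropylsilyl chloride, CC(C)[Si](Cl)(C(C)C)C(C)C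
Why: Standard phenol silylation; the bulky silyl ether tolerates organolithium and hindered alkoxide bases, does not direct ortho-metalation, and can later be removed without touching an aryl methyl ether.

**Step 2**
Reactants: 2 6-(triisopropylsilyloxy)benzofuran
Product: 4 6-(triisopropylsilyloxy)benzofuran-2-carbaldehyde, via 2-lithio-6-(triisopropylsilyloxy)benzofuran 3 (not isolated)
Conditions: n-BuLi, THF, −78 °C; DMF, −78 → 0 °C; aq. NH4Cl
Reagents that add atoms: N,N-dimethylformamide, CN(C)C=O
Why: C2–H is the most acidic position of a benzofuran, so lithiation followed by formylation of the aryllithium with DMF (Bouveault-type aldehyde synthesis) should give the 2-carbaldehyde only.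

**Step 3**
Reactants: 5 diethyl (2-oxopropyl)phosphonate; 6 1-bromo-3-methylbut-2-ene
Product: 7 diethyl (6-methyl-2-oxohept-5-en-3-yl)phosphonate (racemic)
Conditions: NaH, THF, 0 °C; 6, 0 °C → rt
Reagents that add atoms: none
Why: SN2 C-alkylation of the sodium salt of a β-ketophosphonate with a primary allylic bromide is standard, a slight excess of 5 suppresses double alkylation, and the racemic new centre is destroyed in step 4.

**Step 4**
Reactants: 4 6-(triisopropylsilyloxy)benzofuran-2-carbaldehyde; 7 diethyl (6-methyl-2-oxohept-5-en-3-yl)phosphonate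
Product: 8 (E)-6-methyl-3-{[6-(triisopropylsilyloxy)benzofuran-2-yl]methylidene}hept-5-en-2-one
Conditions: NaH, THF, 0 °C; 4, rt → 60 °C
Reagents that add atoms: none
Why: Horner–Wadsworth–Emmons olefination of a non-enolisable heteroaryl aldehyde with an α-branched β-ketophosphonate, in which reversible addition favours the (E)-enone (aryl trans to acetyl); the alkene geometry does not affect the constitution of the key-step product.

**Step 5**
Reactants: 9 2-methylbut-3-en-2-ol; 10 trimethyl orthoacetate
Product: 12 methyl 5-methylhex-4-enoate, via mixed ketene acetal 11 (not isolated)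
Conditions: EtCO2H (cat.), excess 10 neat, 110–140 °C, MeOH distilled off
Reagents that add atoms: none
Why: Johnson–Claisen rearrangement; acid-catalysed exchange gives ketene acetal 11, whose [3,3]-sigmatropic shift trades the tertiary allylic C–O bond for a C–C bond and delivers the trisubstituted alkene of the γ,δ-unsaturated ester.

**Step 6**
Reactants: 12 methyl 5-methylhex-4-enoate; 8 (E)-6-methyl-3-{[6-(triisopropylsilyloxy)benzofuran-2-yl]methylidene}hept-5-en-2-one
Product: 16 all-trans (meso) 5-[6-(triisopropylsilyloxy)benzofuran-2-yl]-4,6-bis(3-methylbut-2-enyl)cyclohexane-1,3-dione, via ester lithium enolate 13 (not isolated), via internal ketone lithium enolate 14 (not isolated), via methyl-side ketone lithium enolate 15 (not isolated)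
Conditions: LiN(i-Pr)2 (LDA, 1.05 equiv), 12 (1.1 equiv), THF, −78 °C; DMPU; 8, −78 → 0 °C; t-BuOH (1 equiv), KOt-Bu (0.2 equiv), 0 °C → rt; cold 1 M HCl to pH 3
Reagents that add atoms: none
Why: Enolate 13 adds to the exocyclic β-carbon of 8 (bond C1'–C2') to give the tetrasubstituted enolate 14, t-BuOH/KOt-Bu relays a proton so that the methyl-side enolate 15 is populated, and 15 attacks the ester carbonyl with loss of methoxide (bond C3'–C4'), the acidic dione then consuming that methoxide. This is the consecutive Michael–Claisen annulation known for 5-arylcyclohexane-1,3-diones from enones and ester or malonate enolates, with the KOt-Bu closure of δ-keto esters as its second half. The single ring closes in the 6-(enolendo)-exo-trig mode, and only the methyl carbon can do so because closure from the internal α-carbon would give a four-membered ring. The step needs 1,4- rather than 1,2-addition and C–C bond formation rather than proton transfer from the acetyl CH3: DMPU loosens the lithium ion pair in favour of conjugate attack, the 1,2-adduct is a crowded tertiary aldolate next to the prenyl-bearing carbon that reverts on warming, and all equilibria drain into the stabilised dione enolate as the only irreversible sink. C5 arises in the Michael step while C4 and C6 remain epimerisable through the open-chain enolates and the enol forms of the product, so the relative configuration is under thermodynamic control and the all-equatorial isomer (both prenyl groups trans to the aryl group, meso) should dominate; other diastereomers share the constitution and converge in step 9. Total base stays close to one equivalent and ends as the non-nucleophilic dione enolate, which together with the bulk of the triisopropylsilyl group should preserve the aryl silyl ether.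

**Step 7**
Reactants: 16 all-trans (meso) 5-[6-(triisopropylsilyloxy)benzofuran-2-yl]-4,6-bis(3-methylbut-2-enyl)cyclohexane-1,3-dione
Product: 17 all-trans 3-methoxy-5-[6-(triisopropylsilyloxy)benzofuran-2-yl]-4,6-bis(3-methylbut-2-enyl)cyclohex-2-en-1-one (racemic)
Conditions: TMSCHN2, toluene/MeOH, 0 °C
Reagents that add atoms: (trimethylsilyl)diazomethane, C[Si](C)(C)C=[N+]=[N-]
Why: The enolised 1,3-dione is a vinylogous carboxylic acid and is O-methylated under neutral conditions; the mirror plane through C2 and C5 of 16 makes both oxygens equivalent, so only one constitution can form, and C2-methylation and acid-induced cyclisation onto a prenyl group are avoided.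

**Step 8**
Reactants: 17 all-trans 3-methoxy-5-[6-(triisopropylsilyloxy)benzofuran-2-yl]-4,6-bis(3-methylbut-2-enyl)cyclohex-2-en-1-one
Product: 19 4,5-trans-1-(tert-butyldimethylsilyloxy)-3-methoxy-5-[6-(triisopropylsilyloxy)benzofuran-2-yl]-4,6-bis(3-methylbut-2-enyl)cyclohexa-1(6),2-diene (racemic), via lithium dienolate 18 (not isolated)
Conditions: LiN(i-Pr)2, THF, −78 °C; TBSOTf, −78 → 0 °C; cold aq. NaHCO3
Reagents that add atoms: tert-butyldimethylsilyl triflate, CC(C)(C)[Si](C)(C)OS(=O)(=O)C(F)(F)F
Why: Kinetic α'-deprotonation of a 3-alkoxycyclohexenone at C6 (the enolate regiochemistry of Stork–Danheiser chemistry) and O-silylation give a 1-silyloxy-3-methoxycyclohexa-1,3-diene that can be dehydrogenated under very mild conditions; the C6 centre disappears and C4/C5 stay trans.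

**Step 9**
Reactants: 19 4,5-trans-1-(tert-butyldimethylsilyloxy)-3-methoxy-5-[6-(triisopropylsilyloxy)benzofuran-2-yl]-4,6-bis(3-methylbut-2-enyl)cyclohexa-1(6),2-diene
Product: 20 2-[3-(tert-butyldimethylsilyloxy)-5-methoxy-2,6-bis(3-methylbut-2-enyl)phenyl]-6-(triisopropylsilyloxy)benzofuran
Conditions: DDQ (1.05 equiv), 2,4,6-collidine, CH2Cl2, −20 → 0 °C
Reagents that add atoms: none
Why: DDQ dehydrogenation of a cyclohexadiene/silyl enol ether: hydride leaves from C5–H, the only C–H whose loss gives a cation stabilised by both ring oxygens and the benzofuran, and collidine takes the C4 proton, so aromatisation runs well below the temperatures at which DDQ attacks prenyl groups, and the phenol emerges silylated, which blocks oxidative chromene closure onto the C2' prenyl group.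

**Step 10**
Reactants: 20 2-[3-(tert-butyldimethylsilyloxy)-5-methoxy-2,6-bis(3-methylbut-2-enyl)phenyl]-6-(triisopropylsilyloxy)benzofuran
Product: 21 2-[3-hydroxy-5-methoxy-2,6-bis(3-methylbut-2-enyl)phenyl]benzofuran-6-ol (CNP0324103.0)
Conditions: n-Bu4NF (2.4 equiv), AcOH (2.4 equiv), THF, 0 °C → rt
Reagents that add atoms: none
Why: Fluoride cleaves both aryl silyl ethers in one operation under acetic acid-buffered, near-neutral conditions, so neither acid-induced chroman formation from the ortho-prenylphenol nor attack on the C5' methyl ether can occur.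

**Compound list**
1 | benzofuran-6-ol | Oc1ccc2ccoc2c1 | starting material
2 | 6-(triisopropylsilyloxy)benzofuran | CC(C)[Si](Oc1ccc2ccoc2c1)(C(C)C)C(C)C | intermediate
3 | 2-lithio-6-(triisopropylsilyloxy)benzofuran | [Li]c1cc2ccc(O[Si](C(C)C)(C(C)C)C(C)C)cc2o1 | intermediate
4 | 6-(triisopropylsilyloxy)benzofuran-2-carbaldehyde | O=Cc1cc2ccc(O[Si](C(C)C)(C(C)C)C(C)C)cc2o1 | intermediate
5 | diethyl (2-oxopropyl)phosphonate | CCOP(=O)(CC(C)=O)OCC | starting material
6 | 1-bromo-3-methylbut-2-ene | CC(C)=CCBr | starting material
7 | diethyl (6-methyl-2-oxohept-5-en-3-yl)phosphonate, racemic | CCOP(=O)(OCC)C(CC=C(C)C)C(C)=O | intermediate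
8 | (E)-6-methyl-3-{[6-(triisopropylsilyloxy)benzofuran-2-yl]methylidene}hept-5-en-2-one | CC(=O)/C(CC=C(C)C)=C/c1cc2ccc(O[Si](C(C)C)(C(C)C)C(C)C)cc2o1 | intermediate
9 | 2-methylbut-3-en-2-ol | CC(C)(O)C=C | starting material
10 | trimethyl orthoacetate | COC(C)(OC)OC | starting material
11 | 3-(1-methoxyvinyloxy)-3-methylbut-1-ene (mixed ketene acetal) | C=C(OC)OC(C)(C)C=C | intermediate
12 | methyl 5-methylhex-4-enoate | COC(=O)CCC=C(C)C | intermediate
13 | lithium enolate of 12 | [Li]OC(OC)=CCC=C(C)C | intermediate
14 | Michael adduct as internal (tetrasubstituted) lithium enolate, diastereomer mixture | CC(O[Li])=C(CC=C(C)C)C(c1cc2ccc(O[Si](C(C)C)(C(C)C)C(C)C)cc2o1)C(CC=C(C)C)C(=O)OC | intermediate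
15 | Michael adduct as methyl-side lithium enolate, diastereomer mixture | C=C(O[Li])C(CC=C(C)C)C(c1cc2ccc(O[Si](C(C)C)(C(C)C)C(C)C)cc2o1)C(CC=C(C)C)C(=O)OC | intermediate
16 | all-trans (meso) 5-[6-(triisopropylsilyloxy)benzofuran-2-yl]-4,6-bis(3-methylbut-2-enyl)cyclohexane-1,3-dione | O=C1CC(=O)[C@H](CC=C(C)C)[C@@H](c2cc3ccc(O[Si](C(C)C)(C(C)C)C(C)C)cc3o2)[C@@H]1CC=C(C)C | intermediate
17 | all-trans 3-methoxy-5-[6-(triisopropylsilyloxy)benzofuran-2-yl]-4,6-bis(3-methylbut-2-enyl)cyclohex-2-en-1-one, racemic (one enantiomer drawn) | COC1=CC(=O)[C@H](CC=C(C)C)[C@@H](c2cc3ccc(O[Si](C(C)C)(C(C)C)C(C)C)cc3o2)[C@@H]1CC=C(C)C | intermediate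
18 | lithium dienolate of 17 (C1–O–Li, C1=C6), racemic | COC1=CC(O[Li])=C(CC=C(C)C)[C@@H](c2cc3ccc(O[Si](C(C)C)(C(C)C)C(C)C)cc3o2)[C@@H]1CC=C(C)C | intermediate
19 | 4,5-trans-1-(tert-butyldimethylsilyloxy)-3-methoxy-5-[6-(triisopropylsilyloxy)benzofuran-2-yl]-4,6-bis(3-methylbut-2-enyl)cyclohexa-1(6),2-diene, racemic | COC1=CC(O[Si](C)(C)C(C)(C)C)=C(CC=C(C)C)[C@@H](c2cc3ccc(O[Si](C(C)C)(C(C)C)C(C)C)cc3o2)[C@@H]1CC=C(C)C | intermediate
20 | 2-[3-(tert-butyldimethylsilyloxy)-5-methoxy-2,6-bis(3-methylbut-2-enyl)phenyl]-6-(triisopropylsilyloxy)benzofuran | COc1cc(O[Si](C)(C)C(C)(C)C)c(CC=C(C)C)c(-c2cc3ccc(O[Si](C(C)C)(C(C)C)C(C)C)cc3o2)c1CC=C(C)C | intermediate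
21 | 2-[3-hydroxy-5-methoxy-2,6-bis(3-methylbut-2-enyl)phenyl]benzofuran-6-ol | COc1cc(O)c(CC=C(C)C)c(-c2cc3ccc(O)cc3o2)c1CC=C(C)C | target

**Step count**
Total steps: 10. Longest linear sequence: 8 (steps 1, 2, 4, 6, 7, 8, 9, 10).

**Steps most likely to fail**

Step 6. Several processes may intervene:
- carbonyl attack by the ester enolate that does not revert;
- proton transfer from the acetyl methyl group to the more basic ester enolate;
- a stalled enolate transposition that leaves the chain open;
- loss of the silyl protecting group to alkoxide.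

The fallback sets out from 12 and 8 and returns at 16, and it separates the two bond formations and replaces the anionic addition by a Lewis acid one. Ester 12 is converted with LiN(i-Pr)2 and TMSCl into 1-methoxy-5-methyl-1-(trimethylsilyloxy)hexa-1,4-diene F1. F1 is added to enone 8 under TiCl4 activation in CH2Cl2 at −78 °C (Mukaiyama–Michael reaction). No basic species is present there, and silyl ketene acetals attack the activated enone at the β-carbon. Aqueous work-up should give the δ-keto ester methyl 4-acetyl-7-methyl-2-(3-methylbut-2-enyl)-3-[6-(triisopropylsilyloxy)benzofuran-2-yl]oct-6-enoate F2. F2 is isolated and then closed on its methyl carbon with KOt-Bu in THF to dione 16.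

Step 9. Risks are oxidation at the allylic positions of the prenyl groups, hydrolysis of the dienol ether by the acidic hydroquinone, or premature desilylation followed by oxidative ring closure of the freed phenol. The fallback sets out from 17 and returns at 21, and it replaces hydride abstraction by α-functionalisation and syn-elimination. Compound 17 is deprotonated with LiN(i-Pr)2 and quenched with PhSeCl at −78 °C. Selenium should enter C6 on the face opposite the C5 aryl group, hence cis to C5–H, giving the 6-phenylselanyl vinylogous ester F3. Oxidation with H2O2/pyridine in CH2Cl2 at 0 °C gives the selenoxide F4. Syn-elimination of F4 into the ring, followed by enolisation, should deliver 3-methoxy-2,4-bis(3-methylbut-2-enyl)-... phenol, namely 5-methoxy-2,6-diprenyl-1-[6-(triisopropylsilyloxy)benzofuran-2-yl]-3-hydroxybenzene F5. n-Bu4NF/AcOH then removes the remaining silyl group to give 21.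

Step 4. Risks are slow addition of the α-branched phosphonate anion to an electron-rich aldehyde, erosion of alkene geometry, and further base-induced condensation at the acetyl methyl group. The fallback sets out from 4 and returns at 8, and it forms the allylic C–C bond instead of the C=C bond. A Morita–Baylis–Hillman reaction of 4 with but-3-en-2-one (DABCO) gives 3-{hydroxy[6-(triisopropylsilyloxy)benzofuran-2-yl]methyl}but-3-en-2-one F6. Ac2O/Et3N/DMAP converts F6 into the allylic acetate F7. SN2' displacement with (CH3)2C=CHMgBr and CuBr·SMe2 in THF at −78 °C attacks the terminal CH2, builds the prenyl group and expels acetate to give the (E)-enone 8.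

**Further compounds**
F1 | step 6 | 1-methoxy-5-methyl-1-(trimethylsilyloxy)hexa-1,4-diene | COC(O[Si](C)(C)C)=CCC=C(C)C
F2 | step 6 | methyl 4-acetyl-7-methyl-2-(3-methylbut-2-enyl)-3-[6-(triisopropylsilyloxy)benzofuran-2-yl]oct-6-enoate (diastereomer mixture) | COC(=O)C(CC=C(C)C)C(c1cc2ccc(O[Si](C(C)C)(C(C)C)C(C)C)cc2o1)C(CC=C(C)C)C(C)=O
F3 | step 9 | 3-methoxy-6-(phenylselanyl)-5-[6-(triisopropylsilyloxy)benzofuran-2-yl]-4,6-bis(3-methylbut-2-enyl)cyclohex-2-en-1-one | COC1=CC(=O)C(CC=C(C)C)([Se]c2ccccc2)C(c2cc3ccc(O[Si](C(C)C)(C(C)C)C(C)C)cc3o2)C1CC=C(C)C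
F4 | step 9 | selenoxide of F3 | COC1=CC(=O)C(CC=C(C)C)([Se](=O)c2ccccc2)C(c2cc3ccc(O[Si](C(C)C)(C(C)C)C(C)C)cc3o2)C1CC=C(C)C
F5 | step 9 | 5-methoxy-2,4-bis(3-methylbut-2-enyl)-3-[6-(triisopropylsilyloxy)benzofuran-2-yl]phenol | COc1cc(O)c(CC=C(C)C)c(-c2cc3ccc(O[Si](C(C)C)(C(C)C)C(C)C)cc3o2)c1CC=C(C)C
F6 | step 4 | 3-{hydroxy[6-(triisopropylsilyloxy)benzofuran-2-yl]methyl}but-3-en-2-one (racemic) | C=C(C(C)=O)C(O)c1cc2ccc(O[Si](C(C)C)(C(C)C)C(C)C)cc2o1
F7 | step 4 | 2-methylidene-3-oxo-1-[6-(triisopropylsilyloxy)benzofuran-2-yl]butyl acetate (racemic) | C=C(C(C)=O)C(OC(C)=O)c1cc2ccc(O[Si](C(C)C)(C(C)C)C(C)C)cc2o1
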